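**Retrosynthetic overview**

1. Target ⇐ C7 CH2OH → CO2H and desilylation ⇐ hydroxyl-directed epoxidation of a 2-ene-1β-ol ⇐ epoxidation/lactonisation across C1=C10 of a 1(10),2-diene 19-ester ⇐ deconjugative C4-methylation of a 1(10),3-diene ester.
2. Key disconnection: rings A and B at once, by an intramolecular diene–yne [4+2] cycloaddition that forms C5–C10 and C1–C2 from a C/D bicyclo[3.2.1]octane carrying a C5=C4(CO2Me)–C3=C2 diene on C6 and a C10≡C1 alkyne on C9.
3. Enabling feature: ring A (C1, C2, C3, C4, C5, C10) shares the bond C5–C10 with the five-membered ring B, whose other atoms C6, C8, C9 form a three-atom tether; C4 carries the C19 carboxyl (the diene's activating group), and the oxygens on C10 and C1 are anti across C1–C10, which is what epoxide opening of the alkene left by the alkyne delivers.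
4. Dienyne ⇐ Ohira–Bestmann alkynylation at C10; diene ester by dibromo-olefination, trans-selective Stille coupling and carbonylation of a C5 aldehyde; C6 by organocatalytic α-hydroxymethylation.
5. Ring order: C (organocatalytic Michael addition, aldol condensation) → D (SmI2 ketyl–alkyne cyclisation) → B and A together (key step) → lactone and epoxide last.

Key step: step 17

Remark (assumption): the SMILES is read as 1β-OH cis to the 2β,3β-epoxide, both anti to the 19,10-lactone; atoms carry gibberellane numbers (C20 absent), β is the face of C18 and H5, α the face of the lactone bridge; 1, 5 and 8 are taken as catalogue compounds.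

**Route**

Step 1
Reactants: 1 3-[(4-methoxybenzyl)oxy]propanal; 2 but-3-en-2-one
Product: 3 (2S)-2-{[(4-methoxybenzyl)oxy]methyl}-5-oxohexanal
Conditions: (S)-2-[diphenyl(trimethylsilyloxy)methyl]pyrrolidine (10 mol %), ethyl 3,4-dihydroxybenzoate (20 mol %), neat, 4 °C
Reagents that add atoms: none
Why: Enamine-catalysed Michael addition of an aldehyde to an enone, in which the (S)-diarylprolinol silyl ether forms the E-enamine and shields one face, so the enone should be attacked from the open face and the future C9 is set (S).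

Step 2
Reactants: 3 (2S)-2-{[(4-methoxybenzyl)oxy]methyl}-5-oxohexanal
Product: 4 (4R)-4-{[(4-methoxybenzyl)oxy]methyl}cyclohex-2-en-1-one
Conditions: dibenzylammonium trifluoroacetate (20 mol %), toluene, 50 °C
Reagents that add atoms: none
Why: Intramolecular aldol condensation of the 1,5-keto aldehyde under mild ammonium carboxylate catalysis should close ring C without epimerising C9 or eliminating the β-alkoxy group.

Step 3
Reactants: 4 (4R)-4-{[(4-methoxybenzyl)oxy]methyl}cyclohex-2-en-1-one; 5 tert-butyl[(1-methoxyethenyl)oxy]dimethylsilane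
Product: 6 methyl 2-[3-(tert-butyldimethylsilyloxy)-6-{[(4-methoxybenzyl)oxy]methyl}cyclohex-2-en-1-yl]acetate (1,6-trans)
Conditions: TBSOTf (5 mol %), CH2Cl2, −78 °C
Reagents that add atoms: none
Why: Mukaiyama–Michael addition with silyl transfer should deliver the CH2CO2Me unit (C6, C5) to C8 trans to the C9 substituent and leave the ketone as its regiodefined C13–C14 silyl enol ether.

Step 4
Reactants: 6 methyl 2-[3-(tert-butyldimethylsilyloxy)-6-{[(4-methoxybenzyl)oxy]methyl}cyclohex-2-en-1-yl]acetate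
Product: 7 methyl 2-[(6R)-6-{[(4-methoxybenzyl)oxy]methyl}-3-oxocyclohex-1-en-1-yl]acetate
Conditions: Pd(OAc)2 (1.1 equiv), MeCN, 40 °C
Reagents that add atoms: none
Why: Saegusa–Ito oxidation (C-palladation of the silyl enol ether at C14, β-hydride elimination of H8) should regenerate the enone, now with the C6 chain on C8; the C8 stereocentre of 6 is erased on purpose.

Step 5
Reactants: 7 methyl 2-[(6R)-6-{[(4-methoxybenzyl)oxy]methyl}-3-oxocyclohex-1-en-1-yl]acetate; 8 tributyl(propa-1,2-dien-1-yl)stannane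
Product: 9 methyl 2-[(1R,2R)-2-{[(4-methoxybenzyl)oxy]methyl}-5-oxo-1-(prop-2-yn-1-yl)cyclohexyl]acetate (propargyl trans to CH2OPMB)
Conditions: TiCl4 (1.2 equiv), CH2Cl2, −78 °C; aq. NaHCO3
Reagents that add atoms: none
Why: Lewis-acid-mediated conjugate propargylation (Hosomi–Sakurai type, SE2′ attack of the allenylstannane) should add anti to the pseudoaxial C9 substituent and create the quaternary C8 with C15–C17 trans to C10.

Step 6
Reactants: 9 methyl 2-[(1R,2R)-2-{[(4-methoxybenzyl)oxy]methyl}-5-oxo-1-(prop-2-yn-1-yl)cyclohexyl]acetate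
Product: 10 methyl 2-[5-hydroxy-2-{[(4-methoxybenzyl)oxy]methyl}-6-methylidenebicyclo[3.2.1]octan-1-yl]acetate (positions 1/2/5/6/7/8 = C8/C9/C13/C16/C15/C14; C9 substituent anti to the C15–C16 bridge)
Conditions: SmI2 (2.5 equiv), HMPA, t-BuOH, THF, 0 → 23 °C
Reagents that add atoms: none
Why: SmI2-mediated ketyl–alkyne reductive cyclisation (5-exo-dig) of the C13 ketyl onto C16 of the axial propargyl group should give the bridgehead tertiary alcohol and the exocyclic methylene, with C13 fixed by the bicyclic bridge.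

Step 7
Reactants: 10 methyl 2-[5-hydroxy-2-{[(4-methoxybenzyl)oxy]methyl}-6-methylidenebicyclo[3.2.1]octan-1-yl]acetate
Product: 11 methyl 2-[5-(tert-butyldimethylsilyloxy)-2-{[(4-methoxybenzyl)oxy]methyl}-6-methylidenebicyclo[3.2.1]octan-1-yl]acetate
Conditions: TBSOTf (1.5 equiv), 2,6-lutidine, CH2Cl2, 0 → 23 °C
Reagents that add atoms: tert-butyldimethylsilyl trifluoromethanesulfonate, CC(C)(C)[Si](C)(C)OS(=O)(=O)C(F)(F)F
Why: Silylation of the hindered tertiary allylic alcohol with the silyl triflate should protect O13 and later prevent hydroxyl-directed oxidation of C16=C17.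

Step 8
Reactants: 11 methyl 2-[5-(tert-butyldimethylsilyloxy)-2-{[(4-methoxybenzyl)oxy]methyl}-6-methylidenebicyclo[3.2.1]octan-1-yl]acetate
Product: 12 2-[5-(tert-butyldimethylsilyloxy)-2-{[(4-methoxybenzyl)oxy]methyl}-6-methylidenebicyclo[3.2.1]octan-1-yl]acetaldehyde
Conditions: i-Bu2AlH (1.1 equiv), CH2Cl2, −78 °C; aq. KNaC4H4O6
Reagents that add atoms: none
Why: Partial ester reduction with i-Bu2AlH at low temperature should stop at the aluminium hemiacetal, which releases the aldehyde (C5) on work-up.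

Step 9
Reactants: 12 2-[5-(tert-butyldimethylsilyloxy)-2-{[(4-methoxybenzyl)oxy]methyl}-6-methylidenebicyclo[3.2.1]octan-1-yl]acetaldehyde
Product: 13 (2S)-2-[5-(tert-butyldimethylsilyloxy)-2-{[(4-methoxybenzyl)oxy]methyl}-6-methylidenebicyclo[3.2.1]octan-1-yl]-3-hydroxypropanal
Conditions: aq. CH2O (37 %, 3 equiv), (R)-2-[diphenyl(trimethylsilyloxy)methyl]pyrrolidine (20 mol %), pH 7 phosphate buffer, toluene, 23 °C
Reagents that add atoms: formaldehyde, C=O
Why: Enamine-catalysed α-hydroxymethylation of the aldehyde, in which the (R)-diarylprolinol silyl ether shields one face of the E-enamine, should set C6 (S) under catalyst control and so place C7 where the 6β-carboxyl is needed.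

Step 10
Reactants: 13 (2S)-2-[5-(tert-butyldimethylsilyloxy)-2-{[(4-methoxybenzyl)oxy]methyl}-6-methylidenebicyclo[3.2.1]octan-1-yl]-3-hydroxypropanal
Product: 14 (2S)-3-(tert-butyldimethylsilyloxy)-2-[5-(tert-butyldimethylsilyloxy)-2-{[(4-methoxybenzyl)oxy]methyl}-6-methylidenebicyclo[3.2.1]octan-1-yl]propanal
Conditions: TBSCl (1.2 equiv), imidazole, CH2Cl2, 0 °C
Reagents that add atoms: tert-butyldimethylsilyl chloride, CC(C)(C)[Si](C)(C)Cl
Why: Selective silylation of the primary alcohol should give a configurationally more robust β-silyloxy aldehyde.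

Step 11
Reactants: 14 (2S)-3-(tert-butyldimethylsilyloxy)-2-[5-(tert-butyldimethylsilyloxy)-2-{[(4-methoxybenzyl)oxy]methyl}-6-methylidenebicyclo[3.2.1]octan-1-yl]propanal
Product: 15 1,1-dibromoalkene (C6 bears CH=CBr2, CH2OTBS and the C8 bridgehead of the bicycle of 11; C6 unchanged)
Conditions: CBr4 (2 equiv), PPh3 (4 equiv), 2,6-lutidine, CH2Cl2, 0 °C
Reagents that add atoms: tetrabromomethane, BrC(Br)(Br)Br
Why: Ramirez dibromo-olefination (first stage of the Corey–Fuchs sequence) should convert the C5 aldehyde into the dibromoalkene carrying C4 under buffered conditions that do not epimerise C6.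

Step 12
Reactants: 15 1,1-dibromoalkene
Product: 16 (Z)-2-bromo-1,3-diene (C6–CH=C(Br)–CH=CH2, vinyl trans to C6, bromine cis to C6)
Conditions: tributyl(vinyl)stannane (1.05 equiv), Pd2(dba)3 (2.5 mol %), P(2-furyl)3 (15 mol %), toluene, 100 °C
Reagents that add atoms: tributyl(vinyl)stannane, C=C[Sn](CCCC)(CCCC)CCCC
Why: Stille coupling of a 1,1-dibromoalkene is selective for the less hindered bromide trans to the alkyl group, so C3=C2 should enter trans to C6 and fix the diene geometry.

Step 13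
Reactants: 16 (Z)-2-bromo-1,3-diene
Product: 17 diene ester, methyl (2Z)-2-ethenyl-3-(C6)prop-2-enoate (CO2Me cis to C6; C9 side chain CH2OPMB)
Conditions: Pd(OAc)2 (5 mol %), 1,3-bis(diphenylphosphino)propane (10 mol %), CO (1 atm), MeOH, Et3N, DMF, 60 °C
Reagents that add atoms: carbon monoxide, [C-]#[O+]; methanol, CO
Why: Palladium-catalysed methoxycarbonylation of the alkenyl bromide (oxidative addition, CO insertion, methanolysis) proceeds with retention and should put C19 on C4 cis to C6.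

Step 14
Reactants: 17 diene ester (CH2OPMB)
Product: 18 diene ester alcohol (C9–CH2OH)
Conditions: DDQ (1.3 equiv), CH2Cl2 / pH 7 buffer, 0 °C
Reagents that add atoms: none
Why: Oxidative cleavage of the 4-methoxybenzyl ether by DDQ should free the C10 alcohol while the silyl ethers, the electron-poor diene and the 16-ene stay untouched.

Step 15
Reactants: 18 diene ester alcohol
Product: 19 diene ester aldehyde (C9–CHO)
Conditions: Dess–Martin periodinane (1.3 equiv), NaHCO3, CH2Cl2, 0 → 23 °C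
Reagents that add atoms: none
Why: Dess–Martin oxidation should give the C10 aldehyde under buffered, non-epimerising conditions.

Step 16
Reactants: 19 diene ester aldehyde
Product: 20 dienyne (C9–C≡CH; diene ester on C6)
Conditions: dimethyl (1-diazo-2-oxopropyl)phosphonate (1.5 equiv), K2CO3 (2 equiv), MeOH, 0 → 23 °C
Reagents that add atoms: dimethyl (1-diazo-2-oxopropyl)phosphonate, CC(=O)C(=[N+]=[N-])P(=O)(OC)OC
Why: Seyferth–Gilbert homologation with the Ohira–Bestmann reagent should convert the aldehyde into the terminal alkyne C10≡C1 under mild carbonate conditions.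

Step 17
Reactants: 20 dienyne
Product: 21 methyl 7,13-bis(tert-butyldimethylsilyloxy)-20-norgibberella-1(10),3,16-trien-19-oate (5β-H, 6α-H, 9β-H)
Conditions: RhCl(PPh3)3 (10 mol %), CF3CH2OH, degassed, 55 °C
Reagents that add atoms: none
Why: RhCl(PPh3)3 binds the alkyne and the s-cis diene and couples C10 with C5 oxidatively to a rhodacycle (σ-alkenyl at C1, η3-allyl over C4–C3–C2); reductive elimination then joins C1 to C2 and releases the 1,4-cyclohexadiene with return of monovalent rhodium. The closest known reaction type is the rhodium- or nickel-catalysed intramolecular [4+2] cycloaddition of 1,3-dien-8-ynes to bicyclo[4.3.0]nonadienes, the metal-mediated counterpart of an intramolecular Diels–Alder reaction of an unactivated alkyne. Ring B closes in the 5-exo sense over the tether C6–C8–C9 (helped by the quaternary C8), and ring A closes as the six-membered cycloaddition ring, its last bond being C1–C2. The only new stereocentre, C5, is controlled by allylic 1,3-strain: the C19 ester on C4 is cis to C6, so H6 lies in the diene plane, C8 and C7 sit on opposite faces, and the alkyne delivered through C8 must add anti to C7, which gives 5β-H. The step needs this facial selectivity, the diene geometry with C6 "outside" (fixed in steps 12 and 13) and chemoselectivity over the C16=C17 methylene, which the tether cannot reach; it must be run air-free because the 1,4-diene aromatises easily.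

Step 18
Reactants: 21 methyl 7,13-bis(tert-butyldimethylsilyloxy)-20-norgibberella-1(10),3,16-trien-19-oate
Product: 22 methyl 7,13-bis(tert-butyldimethylsilyloxy)-20-norgibberella-1(10),2,16-trien-19-oate (4β-CH3, 4α-CO2Me)
Conditions: LiN(i-Pr)2 (1.2 equiv), THF/HMPA, −78 °C; CH3I (3 equiv), −78 → −40 °C
Reagents that add atoms: iodomethane, CI
Why: Deconjugative α-alkylation of the extended ester enolate (deprotonation at the doubly allylic C2, methylation at C4 anti to the C5–C6 bond) should make C18 β and C19 α and leave the conjugated C1(10),C2 diene.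

Step 19
Reactants: 22 methyl 7,13-bis(tert-butyldimethylsilyloxy)-20-norgibberella-1(10),2,16-trien-19-oate
Product: 24 7,13-bis(tert-butyldimethylsilyloxy)-1β-hydroxy-20-norgibberella-2,16-dien-19-oic acid 19,10α-lactone, via 1β,10β-epoxy ester 23 (not isolated)
Conditions: mCPBA (1.05 equiv), CH2Cl2, −20 → 0 °C; then camphorsulfonic acid (10 mol %), 23 °C
Reagents that add atoms: 3-chloroperoxybenzoic acid, O=C(OO)c1cccc(Cl)c1
Why: Peracid epoxidation of the electron-rich trisubstituted C1=C10 bond from the β face (anti to the C19 ester, C6 and C11) followed by acid-promoted epoxy-ester lactonisation, in which the axial C19 ester carbonyl opens the epoxide at tertiary C10 with inversion and the O-methyl lactonium ion is demethylated, should set the 10α-lactone oxygen and the 1β-hydroxyl together.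

Step 20
Reactants: 24 silylated 1β-hydroxy-2-ene lactone
Product: 25 7,13-bis(tert-butyldimethylsilyloxy)-2β,3β-epoxy-1β-hydroxy-20-norgibberell-16-en-19-oic acid 19,10α-lactone
Conditions: VO(acac)2 (5 mol %), t-BuOOH (1.5 equiv), CH2Cl2, 0 → 23 °C
Reagents that add atoms: tert-butyl hydroperoxide, CC(C)(C)OO
Why: Vanadium-catalysed hydroxyl-directed epoxidation should deliver oxygen to C2=C3 syn to the 1β-hydroxyl, while the silylated O13 cannot direct attack on C16=C17.

Step 21
Reactants: 25 silylated epoxy alcohol lactone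
Product: 26 2β,3β-epoxy-1β,7,13-trihydroxy-20-norgibberell-16-en-19-oic acid 19,10α-lactone
Conditions: Bu4NF (4 equiv), AcOH (4 equiv), THF, 23 → 45 °C
Reagents that add atoms: none
Why: Fluoride cleavage of both silyl ethers under acetic acid buffering should keep the medium near neutral so that lactone and epoxide survive.

Step 22
Reactants: 26 triol lactone
Product: 28 2β,3β-epoxy-1β,13-dihydroxy-20-norgibberell-16-ene-7,19-dioic acid 19,10α-lactone (the target gibberellin), via 7-aldehyde 27 (not isolated)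
Conditions: TEMPO (20 mol %), PhI(OAc)2 (2.5 equiv), MeCN/H2O (1:1), 23 °C
Reagents that add atoms: water, O
Why: Nitroxyl-catalysed oxidation is selective for the primary C7 alcohol over the hindered secondary C1 and tertiary C13 alcohols and should carry it through the aldehyde hydrate to the acid.

**Compound list**

1 | 3-[(4-methoxybenzyl)oxy]propanal | O=CCCOCc1ccc(OC)cc1 | starting material
2 | but-3-en-2-one | CC(=O)C=C | starting material
3 | (2S)-2-{[(4-methoxybenzyl)oxy]methyl}-5-oxohexanal | O=C[C@H](COCc1ccc(OC)cc1)CCC(C)=O | intermediate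
4 | (4R)-4-{[(4-methoxybenzyl)oxy]methyl}cyclohex-2-en-1-one | O=C1C=C[C@H](COCc2ccc(OC)cc2)CC1 | intermediate
5 | tert-butyl[(1-methoxyethenyl)oxy]dimethylsilane | C=C(OC)O[Si](C)(C)C(C)(C)C | starting material
6 | methyl 2-[3-(tert-butyldimethylsilyloxy)-6-{[(4-methoxybenzyl)oxy]methyl}cyclohex-2-en-1-yl]acetate, 1,6-trans | COC(=O)C[C@@H]1C=C(O[Si](C)(C)C(C)(C)C)CC[C@H]1COCc1ccc(OC)cc1 | intermediate
7 | methyl 2-[(6R)-6-{[(4-methoxybenzyl)oxy]methyl}-3-oxocyclohex-1-en-1-yl]acetate | O=C1C=C(CC(=O)OC)[C@H](COCc2ccc(OC)cc2)CC1 | intermediate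
8 | tributyl(propa-1,2-dien-1-yl)stannane | C=C=C[Sn](CCCC)(CCCC)CCCC | starting material
9 | methyl 2-[(1R,2R)-2-{[(4-methoxybenzyl)oxy]methyl}-5-oxo-1-(prop-2-yn-1-yl)cyclohexyl]acetate | C#CC[C@]1(CC(=O)OC)CC(=O)CC[C@H]1COCc1ccc(OC)cc1 | intermediate
10 | methyl 2-[5-hydroxy-2-{[(4-methoxybenzyl)oxy]methyl}-6-methylidenebicyclo[3.2.1]octan-1-yl]acetate | C=C1C[C@]2(CC(=O)OC)C[C@@]1(O)CC[C@H]2COCc1ccc(OC)cc1 | intermediate
11 | 13-O-TBS ether of 10 | C=C1C[C@]2(CC(=O)OC)C[C@@]1(O[Si](C)(C)C(C)(C)C)CC[C@H]2COCc1ccc(OC)cc1 | intermediate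
12 | C5 aldehyde (acetaldehyde side chain on C8) | C=C1C[C@]2(CC=O)C[C@@]1(O[Si](C)(C)C(C)(C)C)CC[C@H]2COCc1ccc(OC)cc1 | intermediate
13 | (2S)-α-hydroxymethyl aldehyde | C=C1C[C@]2([C@H](C=O)CO)C[C@@]1(O[Si](C)(C)C(C)(C)C)CC[C@H]2COCc1ccc(OC)cc1 | intermediate
14 | (2S)-β-silyloxy aldehyde | C=C1C[C@]2([C@H](C=O)CO[Si](C)(C)C(C)(C)C)C[C@@]1(O[Si](C)(C)C(C)(C)C)CC[C@H]2COCc1ccc(OC)cc1 | intermediate
15 | 1,1-dibromoalkene | C=C1C[C@]2([C@H](C=C(Br)Br)CO[Si](C)(C)C(C)(C)C)C[C@@]1(O[Si](C)(C)C(C)(C)C)CC[C@H]2COCc1ccc(OC)cc1 | intermediate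
16 | (Z)-2-bromo-1,3-diene | C=C1C[C@]2([C@H](/C=C(/C=C)Br)CO[Si](C)(C)C(C)(C)C)C[C@@]1(O[Si](C)(C)C(C)(C)C)CC[C@H]2COCc1ccc(OC)cc1 | intermediate
17 | (Z)-diene ester, PMB ether | C=C1C[C@]2([C@H](/C=C(/C=C)C(=O)OC)CO[Si](C)(C)C(C)(C)C)C[C@@]1(O[Si](C)(C)C(C)(C)C)CC[C@H]2COCc1ccc(OC)cc1 | intermediate
18 | diene ester alcohol | C=C1C[C@]2([C@H](/C=C(/C=C)C(=O)OC)CO[Si](C)(C)C(C)(C)C)C[C@@]1(O[Si](C)(C)C(C)(C)C)CC[C@H]2CO | intermediate
19 | diene ester aldehyde | C=C1C[C@]2([C@H](/C=C(/C=C)C(=O)OC)CO[Si](C)(C)C(C)(C)C)C[C@@]1(O[Si](C)(C)C(C)(C)C)CC[C@H]2C=O | intermediate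
20 | dienyne | C=C1C[C@]2([C@H](/C=C(/C=C)C(=O)OC)CO[Si](C)(C)C(C)(C)C)C[C@@]1(O[Si](C)(C)C(C)(C)C)CC[C@H]2C#C | intermediate
21 | methyl 7,13-bis(tert-butyldimethylsilyloxy)-20-norgibberella-1(10),3,16-trien-19-oate | C=C1C[C@]23C[C@@]1(O[Si](C)(C)C(C)(C)C)CC[C@H]2C4=CCC=C(C(=O)OC)[C@H]4[C@@H]3CO[Si](C)(C)C(C)(C)C | intermediate
22 | methyl 7,13-bis(tert-butyldimethylsilyloxy)-20-norgibberella-1(10),2,16-trien-19-oate | C=C1C[C@]23C[C@@]1(O[Si](C)(C)C(C)(C)C)CC[C@H]2C4=CC=C[C@@](C)(C(=O)OC)[C@H]4[C@@H]3CO[Si](C)(C)C(C)(C)C | intermediate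
23 | 1β,10β-epoxy ester | C=C1C[C@]23C[C@@]1(O[Si](C)(C)C(C)(C)C)CC[C@H]2[C@@]45O[C@@H]4C=C[C@@](C)(C(=O)OC)[C@H]5[C@@H]3CO[Si](C)(C)C(C)(C)C | intermediate
24 | silylated 1β-hydroxy-2-ene 19,10α-lactone | C=C1C[C@]23C[C@@]1(O[Si](C)(C)C(C)(C)C)CC[C@H]2[C@@]12OC(=O)[C@@](C)([C@H]1[C@@H]3CO[Si](C)(C)C(C)(C)C)C=C[C@H]2O | intermediate
25 | silylated 2β,3β-epoxy-1β-hydroxy lactone | C=C1C[C@]23C[C@@]1(O[Si](C)(C)C(C)(C)C)CC[C@H]2[C@@]12OC(=O)[C@@](C)([C@H]1[C@@H]3CO[Si](C)(C)C(C)(C)C)[C@H]1O[C@H]1[C@H]2O | intermediate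
26 | 2β,3β-epoxy-1β,7,13-triol lactone | C=C1C[C@]23C[C@@]1(O)CC[C@H]2[C@@]12OC(=O)[C@@](C)([C@H]1[C@@H]3CO)[C@H]1O[C@H]1[C@H]2O | intermediate
27 | 7-aldehyde | C=C1C[C@]23C[C@@]1(O)CC[C@H]2[C@@]12OC(=O)[C@@](C)([C@H]1[C@@H]3C=O)[C@H]1O[C@H]1[C@H]2O | intermediate
28 | 2β,3β-epoxy-1β,13-dihydroxy-20-norgibberell-16-ene-7,19-dioic acid 19,10α-lactone (the target gibberellin) | C=C1C[C@]23C[C@@]1(O)CC[C@H]2[C@@]12OC(=O)[C@@](C)([C@H]1[C@@H]3C(=O)O)[C@H]1O[C@H]1[C@H]2O | target

**Totals**

Total step count: 22. Longest linear sequence: 22 steps (from 1 and 2).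

**Steps most likely to fail**

Step 17. The cycloaddition may be slow, with the terminal alkyne oligomerising at rhodium or the ester diene polymerising, and facial control at C5 may erode. The fallback sets out from 16 and postpones carbonylation, so the ring closure is done thermally on a neutral halodiene. DDQ deprotection of 16 should give the bromodiene alcohol F1, and Dess–Martin oxidation the bromodiene aldehyde F2. The Ohira–Bestmann reagent should then give the bromodienyne F3. A metal-free intramolecular Diels–Alder reaction (toluene, 2,6-di-tert-butyl-4-methylphenol, 160 °C, sealed tube) should give the tetracyclic alkenyl bromide F4, with C5 again under allylic 1,3-strain control from the cis bromine. Palladium-catalysed methoxycarbonylation as in step 13 returns to 21.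

Step 19. The peracid may also attack the C16=C17 methylene, or the vinyl epoxide may ionise at allylic C1 before the ester closes on C10. The fallback sets out from 22 and replaces the peracid by hydroxyl-directed oxidation. HF·pyridine buffered with pyridine (THF, 0 °C) should remove only the primary silyl ether to give the C7 alcohol F5. VO(acac)2 / t-BuOOH, directed by the bis-homoallylic C7 hydroxyl on the β face, should give the 1β,10β-epoxide F6. Camphorsulfonic acid should lactonise it to the 7-hydroxy lactone F7. A second vanadium-catalysed epoxidation, now directed by the 1β-hydroxyl, should give the 2β,3β-epoxide F8. Bu4NF / AcOH then returns to 26.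

Step 9. Enamine formation from the neopentyl-type aldehyde may be sluggish; that would allow dehydration of the product to the α-methylene aldehyde and loss of catalyst control at C6. The fallback sets out from 11 and uses auxiliary control. LiOH (THF/H2O) should give the acid F9. Pivaloyl chloride / Et3N, then the lithium salt of (R)-4-benzyl-1,3-oxazolidin-2-one, should give the imide F10. Titanium-enolate hydroxymethylation (TiCl4, i-Pr2NEt, 1,3,5-trioxane) should give the hydroxymethyl imide F11. TBSCl / imidazole should give the silyl ether imide F12. LiBH4 should cleave the auxiliary reductively to the primary alcohol F13. Dess–Martin oxidation returns to 14.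

Further compounds
F1 | step 17 | bromodiene alcohol | C=C1C[C@]2([C@H](/C=C(/C=C)Br)CO[Si](C)(C)C(C)(C)C)C[C@@]1(O[Si](C)(C)C(C)(C)C)CC[C@H]2CO
F2 | step 17 | bromodiene aldehyde | C=C1C[C@]2([C@H](/C=C(/C=C)Br)CO[Si](C)(C)C(C)(C)C)C[C@@]1(O[Si](C)(C)C(C)(C)C)CC[C@H]2C=O
F3 | step 17 | bromodienyne | C=C1C[C@]2([C@H](/C=C(/C=C)Br)CO[Si](C)(C)C(C)(C)C)C[C@@]1(O[Si](C)(C)C(C)(C)C)CC[C@H]2C#C
F4 | step 17 | tetracyclic alkenyl bromide | C=C1C[C@]23C[C@@]1(O[Si](C)(C)C(C)(C)C)CC[C@H]2C4=CCC=C(Br)[C@H]4[C@@H]3CO[Si](C)(C)C(C)(C)C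
F5 | step 19 | C7 alcohol of 22 | C=C1C[C@]23C[C@@]1(O[Si](C)(C)C(C)(C)C)CC[C@H]2C4=CC=C[C@@](C)(C(=O)OC)[C@H]4[C@@H]3CO
F6 | step 19 | 1β,10β-epoxide of F5 | C=C1C[C@]23C[C@@]1(O[Si](C)(C)C(C)(C)C)CC[C@H]2[C@@]45O[C@@H]4C=C[C@@](C)(C(=O)OC)[C@H]5[C@@H]3CO
F7 | step 19 | 7-hydroxy lactone | C=C1C[C@]23C[C@@]1(O[Si](C)(C)C(C)(C)C)CC[C@H]2[C@@]12OC(=O)[C@@](C)([C@H]1[C@@H]3CO)C=C[C@H]2O
F8 | step 19 | 2β,3β-epoxide of F7 | C=C1C[C@]23C[C@@]1(O[Si](C)(C)C(C)(C)C)CC[C@H]2[C@@]12OC(=O)[C@@](C)([C@H]1[C@@H]3CO)[C@H]1O[C@H]1[C@H]2O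
F9 | step 9 | carboxylic acid from 11 | C=C1C[C@]2(CC(=O)O)C[C@@]1(O[Si](C)(C)C(C)(C)C)CC[C@H]2COCc1ccc(OC)cc1
F10 | step 9 | N-acyl (R)-4-benzyloxazolidinone | C=C1C[C@]2(CC(=O)N3C(=O)OC[C@H]3Cc3ccccc3)C[C@@]1(O[Si](C)(C)C(C)(C)C)CC[C@H]2COCc1ccc(OC)cc1
F11 | step 9 | hydroxymethyl imide | C=C1C[C@]2([C@H](C(=O)N3C(=O)OC[C@H]3Cc3ccccc3)CO)C[C@@]1(O[Si](C)(C)C(C)(C)C)CC[C@H]2COCc1ccc(OC)cc1
F12 | step 9 | silyl ether imide | C=C1C[C@]2([C@H](C(=O)N3C(=O)OC[C@H]3Cc3ccccc3)CO[Si](C)(C)C(C)(C)C)C[C@@]1(O[Si](C)(C)C(C)(C)C)CC[C@H]2COCc1ccc(OC)cc1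
F13 | step 9 | primary alcohol (C5 as CH2OH) | C=C1C[C@]2([C@H](CO)CO[Si](C)(C)C(C)(C)C)C[C@@]1(O[Si](C)(C)C(C)(C)C)CC[C@H]2COCc1ccc(OC)cc1
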